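Ask first what would have to be true of the numbers for the Tuesday's run to come out faster or slower than the Thursday's run at equal c(starting material), and you have the way into the other two questions as well.

| flask | starting material | target | time |
|---|---|---|---|
| Thursday's | 300 mM |  |  |
| Tuesday's | 120 mM |  |  |
| Sunday's | 450 mM |  |  |
| Monday's | 300 mM | 150 mM |  |
| Wednesday's | 900 mM |  | 130 h |

- Thursday's run (time / h: [target] / mM): 26: 56; 52: 125; 78: 167; 100: 206; 130: 234
- Tuesday's run (time / h: [target] / mM): 26: 39; 52: 67; 78: 88; 100: 101; 130: 114
- Sunday's run (time / h: [target] / mM): 26: 75; 52: 150; 78: 217; 100: 258; 130: 316
- Monday's run (time / h: [target] / mM): 26: 204; 52: 269; 78: 320; 100: 348; 130: 383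

(scatter of a reading: 4 mM)

1. the power of [starting material] that the first rate follows, about the charge of the Thursday's run; measure it at two percent of starting material made into target (one fixed amount of target, the same in the runs compared)
2. the Tuesday's run starts with 180 mM less of starting material than the Thursday's run, and with no target. Compared where both hold the same amount of starting material, once fifteen percent of what the Tuesday's run was charged with has turned into target, is the Tuesday's run faster, slower or alike (within a tenth)?
3. target in the Wednesday's run at 130 h, as a share of the starting material charged

- Overall: starting material -> target.
- Constant volume, constant temperature.
- Bound and free are read together.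
- An order is taken over about fifteen percent of the charge, up and down.

For that outcome, the rate would have to follow more than c(starting material): the target already present, perhaps, or the hours a flask has stood. So look for two stretches that start from the same holding. The Sunday's run has made 150 mM at 52 h, so it then holds 0.300 M, the charge of the Thursday's run, and over the next 78.0 h it adds 0.166 M, while the Thursday's run makes 167 mM in its first 78 h. A rate differing by 10.0% would open a gap near 16.7 mM, but the gap read here, from readings scattered by 4 mM, is 1.00 mM, so the Sunday's and the Thursday's run show no such difference, and I carry that over to the Tuesday's run and reckon alike.

The rate then needs a form in c(starting material). From the Tuesday's to the Sunday's run, the target at 26 h follows the charge to the power 0.495, about a half, which is my order. Under a square-root law the root of c(starting material) falls steadily, so define the root pace as the rate of a flask holding 300 mM: twice the drop in the root of c(starting material) times the root of 300 mM, divided by the hours. The whole of the Sunday's run gives 2.57 mM/h. Carried to the Wednesday's run over 130 h, it gives a share of 53.9%.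

The forecast gives order 0.4, alike and 49%, calling its last figure “an extrapolation beyond the charges tested”, so it shares my alike but has a lower order and a lower share than mine.

The simulation gives order 0.56, alike and 56.2%.

    2 starting material ⇌ substrate dimer, settled at all times (38.70 /M)
    starting material → target (0.03049 /h)
    starting material → target (0.01620 /h)

Where both runs hold the same c(starting material), the rate of the Tuesday's run over that of the Thursday's run is 1.0. Read back from the share of the Wednesday's run, the root pace is 2.70 mM/h, higher than the 2.57 mM/h of the Sunday's run. That 2.57 mM/h puts the target of the Tuesday's run at half the charge after a reckoned 43.3 h, and the Tuesday's run gets there at 46.4 h.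

The runs were computed from invented constants, noise included.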